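# Proposed synthesis of CNP0289180.1 by citronellal Michael–aldol annulation with a ring C vinyl ketone

## The problem

The target is a primary (E)-allylic alcohol on a 6-7-7 carbocyclic core, numbered here as follows. C1 is the exocyclic methylene carbon on C2. Ring C is C2–C3–C4–C5–C6–C25–C24, ring B is C6–C7–C8–C9–C23–C24–C25 and ring A is C9–C10–C12–C13–C14–C23, with methyl C11 on C10. The side chain C15–C22 (methyl C16 on C15, methyl C21 on C20, hydroxymethyl C22) sits on C14.

Rings B and C share C6, C25 and C24 and form a bicyclo[4.4.1]undecane with a bridgehead double bond C5=C6. Ring A is fused to ring B across C9–C23 and carries the tetrasubstituted alkene C9=C10.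

Four stereocentres must be set; in this numbering the target is (14S,15S,19E,23R,24S):

- C15 (S) lies in the chain and is best bought.
- C14 (S) is next to C15 but is hardly controlled by it.
- C23 (R) carries its ring B bond trans to the C14 substituent, so C14 can control it.
- C24 (S) is a bridgehead. Its configuration is the sense of twist of the bicycle, so it can only be fixed when ring B or ring C closes.

The allylic alcohol, the C1=C2 methylene, the strained C5=C6 alkene and the C9=C10 alkene exclude strong protic acid, hydrogenation and unselective oxidants late in the route.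

The enabling feature is that C23 and C14–C22 are the ten carbons of (S)-citronellal, with the aldehyde carbon at C23 and the α-carbon at C14. Ring A is a cyclohexene whose C10 can be a ketone, so ring A can close around the aldehyde by forming C13–C14 and C9–C23.

## Retrosynthesis

**O–Si and C1=C2.** Target 24 is traced to its silyl ether 23 and then to ketone 22 by removing C1. A ketone at C2 is the natural handle because it also activates C24, the carbon through which ring B is closed. The forward steps are a methylenation and a fluoride desilylation, neither of which touches the alkenes.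

**C24–CO2Me.** Ketone 22 is traced to β-keto ester 21. The extra ester costs one step to remove, but it makes C24 the only nucleophilic position of ring C and lets ring C be stored as a regiodefined silyl enol ether. The forward reaction must remove the ester without moving C5=C6 and must place H-24 where the ester was.

**C10–C11.** Methyl C11 of 21 is cut to give enol triflate 20, which comes from silyl enol ether 19. The alternative, methyl addition to a C10 ketone followed by dehydration, would give alkene regioisomers. The enol derivative instead fixes C9=C10 because it is born in the preceding conjugate addition.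

**C23–C24, ring B.** Silyl enol ether 19 is opened to cyclohexenone 18. Cutting C8–C9 or C6–C7 instead would leave two adjacent stereocentres to be joined intermolecularly. The chosen cut makes C23–C24 inside a seven-membered ring, with C14 directing the face of C23 and the tether directing C24. The forward Mukaiyama–Michael addition must also deliver the C10 enolate as a silyl enol ether.

**C13–C14 and C9–C23, ring A.** Enone 18 is divided through keto aldehyde 17 into aldehyde 6 and vinyl ketone 16. This is the most convergent cut of the molecule: 6 brings C15 and the whole side chain, 16 brings ring C with its bridgehead alkene in place. The forward reaction must set C14 under catalyst control and leave the masked β-keto ester untouched.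

**Ring C.** Vinyl ketone 16 comes from Weinreb amide 15 and a vinyl nucleophile. Amide 15 is the formal [4+3] adduct (through divinylcyclopropane 14) of siloxyvinyl diazoester 9 and diene 13, which forms C24–C25 and C3–C4. The cycloaddition gives the cycloheptadiene, the ester and the enol ether in one step. It asks only that the carbenoid choose the 1,1-disubstituted double bond of 13.

**Small pieces.** Diene 13 arises by enyne cross-metathesis of alkyne 12, made through acyl imidazole 11 from hex-5-ynoic acid 10. Diazoester 9 comes from diazo ketoester 8 and methyl acetoacetate 7.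

**Aldehyde.** Aldehyde 6 is traced through alcohol 5, silyl ether 4, allylic alcohol 3 and acetate 2 to (S)-citronellol 1. The cut at C22–O (allylic oxidation) is preferred to building the trisubstituted alkene, because the (E)-geometry then follows from the mechanism of the oxidation.

## Roads not taken

**Alternative 1:** Equilibrating enolate cycloalkylation closing ring B.

- **Cut and key step.** The cut is C8–C9. Forward, KOt-Bu in t-BuOH equilibrates the enolates of iodo ketone A1 and the C9 enolate displaces the primary iodide at C8, giving bridged tricyclic ketone A2.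
- **Merits.** No auxiliary ester is needed, so there is no decarboxylation. The C1=C2 methylene is already present, and the ring size leaves only the C9 enolate able to cyclise. After ring closure this road is two or three steps shorter than the chosen one.
- **Weak points.** The iodide is homoallylic to C5=C6, so E2 elimination to a conjugated diene competes directly under alkoxide. Seven-membered ring formation by alkylation is entropically slow. A2 has a C10 ketone with no regiochemical memory, so C9=C10 must be made by a thermodynamic enolisation that also has C12 to choose from. A1 needs C23 and C24 to be joined beforehand between two separate rings with control of both centres.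
- **Comparison.** The chosen plan offers the C9=C10 enol derivative as a direct product of ring closure, and forms C23–C24 intramolecularly.

**Alternative 2:** Type 2 rhodium (5+2) of vinylcyclopropane and allene.

- **Cut and key step.** The cuts are C24–C25 and C2–C3. Forward, [Rh(CO)2Cl]2 (monovalent rhodium) opens the cyclopropane of the 2-cyclopropylallyl arm of allene–vinylcyclopropane A3 and joins it to the internal allene double bond. This closes rings B and C and gives the silyl ether A4 of the target directly.
- **Merits.** This is clearly the most direct endgame. The bridgehead alkene, the exocyclic methylene and C24 arise in one step, and only a desilylation remains. The chosen plan needs six steps after ring B closure.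
- **Weak points.** All risk sits in one late step on the most valuable intermediate. The internal allene double bond must react rather than the terminal one, the facial sense at C24 depends on a tether through a tetrasubstituted cyclohexene, and rhodium may isomerise the allene. A3 itself, with trans C14/C23, the C9=C10 alkene, an allene and a vinylcyclopropane, is a long linear synthesis.
- **Comparison.** The chosen plan offers reaction classes in routine use at every step, cheap fragments, catalyst control of C14, and failures that can be repaired locally.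

Key step: step 12

## Route

Assumption: the divinylcyclopropane 14 forms as a racemate and partly as its trans isomer; both converge on achiral 15 on heating, so step 10 needs no stereocontrol.

Step 1
Reactants: 1 (S)-citronellol
Product: 2 (S)-citronellyl acetate
Conditions: Ac2O, Et3N, DMAP (cat.), CH2Cl2, 0 °C to rt
Reagents that add atoms: acetic anhydride, CC(=O)OC(C)=O
Why: Acylation of the primary alcohol; the acetate masks O-1 during the allylic oxidation and can later be removed beside a silyl ether.

Step 2
Reactants: 2 (S)-citronellyl acetate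
Product: 3 (3S,6E)-8-hydroxy-3,7-dimethyloct-6-en-1-yl acetate
Conditions: SeO2 (cat.), t-BuOOH, salicylic acid (cat.), CH2Cl2, rt
Reagents that add atoms: tert-butyl hydroperoxide, CC(C)(C)OO (oxygen passed on through SeO2, O=[Se]=O)
Why: Catalytic SeO2 allylic oxidation (ene reaction, then 2,3-sigmatropic shift) oxidises the methyl group trans to the chain, which should give the (E)-allylic alcohol; any over-oxidised enal is separated here.

Step 3
Reactants: 3 (3S,6E)-8-hydroxy-3,7-dimethyloct-6-en-1-yl acetate
Product: 4 (3S,6E)-8-[(tert-butyldiphenylsilyl)oxy]-3,7-dimethyloct-6-en-1-yl acetate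
Conditions: TBDPSCl, imidazole, DMF, rt
Reagents that add atoms: tert-butyl(chloro)diphenylsilane, CC(C)(C)[Si](Cl)(c1ccccc1)c1ccccc1
Why: Imidazole-assisted silylation; the diphenyl-tert-butylsilyl group is chosen because it must outlast a silyl Lewis acid, CsF and hot wet DMSO and still fall to fluoride at the end.

Step 4
Reactants: 4 (3S,6E)-8-[(tert-butyldiphenylsilyl)oxy]-3,7-dimethyloct-6-en-1-yl acetate
Product: 5 (3S,6E)-8-[(tert-butyldiphenylsilyl)oxy]-3,7-dimethyloct-6-en-1-ol
Conditions: K2CO3, MeOH, rt
Reagents that add atoms: none
Why: Transesterification removes the acetate; the silyl ether is stable to methanolic carbonate.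

Step 5
Reactants: 5 (3S,6E)-8-[(tert-butyldiphenylsilyl)oxy]-3,7-dimethyloct-6-en-1-ol
Product: 6 (3S,6E)-8-[(tert-butyldiphenylsilyl)oxy]-3,7-dimethyloct-6-enal
Conditions: TEMPO (cat.), PhI(OAc)2, CH2Cl2, rt
Reagents that add atoms: none
Why: Oxoammonium oxidation of a primary alcohol stops at the aldehyde and leaves the alkene, the silyl ether and the β-stereocentre alone.

Step 6
Reactants: 7 methyl acetoacetate
Product: 8 methyl 2-diazo-3-oxobutanoate
Conditions: 4-acetamidobenzenesulfonyl azide, Et3N, MeCN, 0 °C to rt
Reagents that add atoms: 4-acetamidobenzenesulfonyl azide, CC(=O)Nc1ccc(cc1)S(=O)(=O)N=[N+]=[N-]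
Why: Regitz diazo transfer to an active methylene compound.

Step 7
Reactants: 8 methyl 2-diazo-3-oxobutanoate
Product: 9 methyl 3-[(tert-butyldimethylsilyl)oxy]-2-diazobut-3-enoate
Conditions: TBSOTf, Et3N, CH2Cl2, 0 °C
Reagents that add atoms: tert-butyldimethylsilyl trifluoromethanesulfonate, CC(C)(C)[Si](C)(C)OS(=O)(=O)C(F)(F)F
Why: Soft enolisation and O-silylation of the acetyl group give the siloxyvinyl diazoester, a standard donor/acceptor carbenoid precursor; it is used without storage.

Step 8
Reactants: 10 hex-5-ynoic acid
Product: 12 N-methoxy-N-methylhex-5-ynamide, via acyl imidazole 11 (not isolated)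
Conditions: 1,1'-carbonyldiimidazole, CH2Cl2, rt; then MeNHOMe·HCl, rt
Reagents that add atoms: N,O-dimethylhydroxylamine hydrochloride, CNOC.Cl; 1,1'-carbonyldiimidazole, O=C(n1ccnc1)n1ccnc1 (its imidazole stays only in 11)
Why: Acid activation as the acyl imidazole and aminolysis give the Weinreb amide, the latent vinyl ketone carbonyl C10.

Step 9
Reactants: 12 N-methoxy-N-methylhex-5-ynamide
Product: 13 N-methoxy-N-methyl-5-methylidenehept-6-enamide
Conditions: second-generation Grubbs catalyst, (H2IMes)(PCy3)Cl2Ru=CHPh (5 mol%), ethylene (1 atm), toluene, 80 °C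
Reagents that add atoms: ethylene, C=C
Why: Cross enyne metathesis of a terminal alkyne with ethylene: the ruthenium methylidene adds across the triple bond and ethylene releases the vinylcarbene, which should give the 2-substituted buta-1,3-diene.

Step 10
Reactants: 9 methyl 3-[(tert-butyldimethylsilyl)oxy]-2-diazobut-3-enoate; 13 N-methoxy-N-methyl-5-methylidenehept-6-enamide
Product: 15 methyl 2-[(tert-butyldimethylsilyl)oxy]-6-{4-[methoxy(methyl)amino]-4-oxobutyl}cyclohepta-1,5-diene-1-carboxylate, via cis-divinylcyclopropane 14 (not isolated)
Conditions: Rh2(OAc)4 (1 mol%), CH2Cl2, reflux, slow addition of 9; then toluene, 110 °C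
Reagents that add atoms: none
Why: Tandem cyclopropanation–Cope rearrangement (formal [4+3]): the electrophilic rhodium vinylcarbenoid should attack the methylene carbon of the more electron-rich 1,1-disubstituted double bond, where positive charge develops at a tertiary allylic carbon, and the cis-divinylcyclopropane rearranges through a boat transition state to the 1,4-cycloheptadiene. Heating converts any trans isomer, and the product is achiral.

Step 11
Reactants: 15 methyl 2-[(tert-butyldimethylsilyl)oxy]-6-{4-[methoxy(methyl)amino]-4-oxobutyl}cyclohepta-1,5-diene-1-carboxylate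
Product: 16 methyl 2-[(tert-butyldimethylsilyl)oxy]-6-(4-oxohex-5-en-1-yl)cyclohepta-1,5-diene-1-carboxylate
Conditions: CH2=CHMgBr, THF, −78 to 0 °C; cold aq. NH4Cl
Reagents that add atoms: vinylmagnesium bromide, C=C[Mg]Br
Why: Weinreb ketone synthesis: the magnesium chelate of the tetrahedral adduct stops after one addition, and the amide is far more electrophilic than the vinylogous carbonate ester on ring C. A cold quench and prompt use keep the liberated amine from adding to the enone.

Step 12
Reactants: 6 (3S,6E)-8-[(tert-butyldiphenylsilyl)oxy]-3,7-dimethyloct-6-enal; 16 methyl 2-[(tert-butyldimethylsilyl)oxy]-6-(4-oxohex-5-en-1-yl)cyclohepta-1,5-diene-1-carboxylate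
Product: 18 methyl 2-[(tert-butyldimethylsilyl)oxy]-6-{2-[(3S)-3-[(2S,5E)-7-[(tert-butyldiphenylsilyl)oxy]-6-methylhept-5-en-2-yl]-6-oxocyclohex-1-en-1-yl]ethyl}cyclohepta-1,5-diene-1-carboxylate, via keto aldehyde 17 (not isolated)
Conditions: (S)-α,α-diphenylprolinol trimethylsilyl ether (20 mol%), ethyl 3,4-dihydroxybenzoate (20 mol%), 6 (1.5 equiv), CH2Cl2, 4 °C; then Bn2NH·CF3CO2H, toluene, 50 °C
Reagents that add atoms: none
Why: The amine condenses with 6 to the (E)-enamine, whose C14 adds to the terminal carbon C13 of vinyl ketone 16 (activated by hydrogen bonding to the catechol co-catalyst), and hydrolysis of the iminium ion releases keto aldehyde 17 and the catalyst. The closest known reaction type is the amine-catalysed Michael addition of α-unbranched aldehydes to alkyl vinyl ketones followed by aldol condensation to 4-substituted cyclohexenones, which has been run on citronellal itself. Ring A then closes by a 6-(enolendo)-exo-trig aldol addition of the ketone α-carbon C9 to the aldehyde carbon C23, through the iminium ion formed with dibenzylamine, and E1cB loss of water; attack from C12 would give a four-membered ring and does not compete. C14 is the only new stereocentre: the CPh2(OSiMe3) group of the (S)-catalyst blocks one face of the anti-enamine, C13 is delivered to the other face, and this should give 14S. The neighbouring C15 centre exerts only a weak bias, which the catalyst overrides. The step needs chemoselectivity for Michael addition over self-aldol reaction of 6, which the bulky catalyst provides, and it needs the β-keto ester of ring C to stay silent, which its silyl enol ether ensures. The ammonium salt is chosen over hydroxide so that neither the vinylogous silyl ester nor the configuration at C14 is put at risk.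

Step 13
Reactants: 18 (cyclohexenone from step 12)
Product: 19 tricyclic β-keto ester with the C9=C10 silyl enol ether: skeleton and numbering of 24, C2 as ketone, CO2Me on C24 in place of H-24, OTBS on C10, O-22 as TBDPS ether; C14, C15 and C23 arranged as in 24, ester on the outward bridgehead face
Conditions: Me3SiNTf2 (10 mol%), CH2Cl2, −78 °C; Et3N quench
Reagents that add atoms: none
Why: Intramolecular Mukaiyama–Michael addition: the silyl triflimide activates the enone carbonyl, C24 of the silyl enol ether attacks C23 in a 7-endo-trig closure, and the silyl group passes to the next enone, so the C10 enolate is kept as the C9=C10 silyl enol ether. C24 should enter axially on the face of ring A opposite the C14 side chain (H-14 and H-23 trans). Ring C should turn its bulky C2(OSi) end away from C14, so that C14 lies on the side of the one-carbon bridge C25, which fixes the quaternary C24 with the ester outward.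

Step 14
Reactants: 19 (silyl enol ether from step 13)
Product: 20 enol triflate: as 19 with OSO2CF3 on C10 in place of OTBS
Conditions: CsF, PhNTf2, DME, rt
Reagents that add atoms: N-phenylbis(trifluoromethanesulfonimide), O=S(=O)(N(c1ccccc1)S(=O)(=O)C(F)(F)F)C(F)(F)F
Why: Fluoride cleaves the enol Si–O bond and the cesium enolate is O-sulfonylated before it can equilibrate, a regiospecific silyl enol ether to enol triflate exchange; the alkyl silyl ether reacts much more slowly.

Step 15
Reactants: 20 (enol triflate from step 14)
Product: 21 methylated β-keto ester: as 20 with methyl C11 on C10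
Conditions: Pd(PPh3)4 (10 mol%), trimethylboroxine, K2CO3, 1,4-dioxane, 90 °C
Reagents that add atoms: trimethylboroxine, CB1OB(C)OB(C)O1
Why: Suzuki–Miyaura methylation of an enol triflate under zerovalent palladium catalysis; the non-enolisable β-keto ester and the silyl ether should be inert under nearly anhydrous carbonate conditions.

Step 16
Reactants: 21 (methylated β-keto ester from step 15)
Product: 22 (14S,15S,19E,23R,24S) C2 ketone: 24 with C=O at C2 in place of C1=C2 and O-22 as TBDPS ether
Conditions: LiCl, DMSO, H2O, 150 °C
Reagents that add atoms: none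
Why: Krapcho dealkoxycarbonylation: chloride removes the ester methyl group by SN2, the carboxylate loses CO2 and water protonates the bridgehead enolate. The inner face of that enolate is closed by the bicycle, so the proton should take the place the ester left and C24 keeps its configuration.

Step 17
Reactants: 22 (C2 ketone from step 16)
Product: 23 tert-butyldiphenylsilyl ether of the target
Conditions: Ph3PCH3Br, KOt-Bu, THF, 0 °C to rt
Reagents that add atoms: methyltriphenylphosphonium bromide, [Br-].C[P+](c1ccccc1)(c1ccccc1)c1ccccc1
Why: Wittig methylenation of the C2 ketone; enolisation toward C3 is harmless and enolisation toward the bridgehead C24 can only return the same configuration.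

Step 18
Reactants: 23 tert-butyldiphenylsilyl ether of the target
Product: 24 CNP0289180.1, (14S,15S,19E,23R,24S) in the numbering of "The problem"
Conditions: n-Bu4NF, THF, 0 °C to rt
Reagents that add atoms: none
Why: Fluoride cleavage of the silyl ether; no acid is involved, so the bridgehead and exocyclic alkenes are not at risk.

## Compound list

1 | (S)-citronellol | OCC[C@@H](C)CCC=C(C)C | starting material
2 | (S)-citronellyl acetate | CC(=O)OCC[C@@H](C)CCC=C(C)C | intermediate
3 | (3S,6E)-8-hydroxy-3,7-dimethyloct-6-en-1-yl acetate | CC(=O)OCC[C@@H](C)CC/C=C(\C)CO | intermediate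
4 | (3S,6E)-8-[(tert-butyldiphenylsilyl)oxy]-3,7-dimethyloct-6-en-1-yl acetate | CC(=O)OCC[C@@H](C)CC/C=C(\C)CO[Si](c1ccccc1)(c1ccccc1)C(C)(C)C | intermediate
5 | (3S,6E)-8-[(tert-butyldiphenylsilyl)oxy]-3,7-dimethyloct-6-en-1-ol | OCC[C@@H](C)CC/C=C(\C)CO[Si](c1ccccc1)(c1ccccc1)C(C)(C)C | intermediate
6 | (3S,6E)-8-[(tert-butyldiphenylsilyl)oxy]-3,7-dimethyloct-6-enal | O=CC[C@@H](C)CC/C=C(\C)CO[Si](c1ccccc1)(c1ccccc1)C(C)(C)C | intermediate
7 | methyl acetoacetate | CC(=O)CC(=O)OC | starting material
8 | methyl 2-diazo-3-oxobutanoate | CC(=O)C(=[N+]=[N-])C(=O)OC | intermediate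
9 | methyl 3-[(tert-butyldimethylsilyl)oxy]-2-diazobut-3-enoate | C=C(O[Si](C)(C)C(C)(C)C)C(=[N+]=[N-])C(=O)OC | intermediate
10 | hex-5-ynoic acid | C#CCCCC(=O)O | starting material
11 | 1-(imidazol-1-yl)hex-5-yn-1-one (acyl imidazole) | C#CCCCC(=O)n1ccnc1 | intermediate (not isolated)
12 | N-methoxy-N-methylhex-5-ynamide | C#CCCCC(=O)N(C)OC | intermediate
13 | N-methoxy-N-methyl-5-methylidenehept-6-enamide | C=CC(=C)CCCC(=O)N(C)OC | intermediate
14 | methyl 1-{1-[(tert-butyldimethylsilyl)oxy]ethenyl}-2-ethenyl-2-{4-[methoxy(methyl)amino]-4-oxobutyl}cyclopropane-1-carboxylate, the two vinyl groups cis, racemic (one enantiomer drawn) | C=C(O[Si](C)(C)C(C)(C)C)[C@]1(C(=O)OC)C[C@@]1(C=C)CCCC(=O)N(C)OC | intermediate (not isolated)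
15 | methyl 2-[(tert-butyldimethylsilyl)oxy]-6-{4-[methoxy(methyl)amino]-4-oxobutyl}cyclohepta-1,5-diene-1-carboxylate | CON(C)C(=O)CCCC1=CCCC(O[Si](C)(C)C(C)(C)C)=C(C(=O)OC)C1 | intermediate
16 | methyl 2-[(tert-butyldimethylsilyl)oxy]-6-(4-oxohex-5-en-1-yl)cyclohepta-1,5-diene-1-carboxylate | C=CC(=O)CCCC1=CCCC(O[Si](C)(C)C(C)(C)C)=C(C(=O)OC)C1 | intermediate
17 | methyl 2-[(tert-butyldimethylsilyl)oxy]-6-[(7S,8S,11E)-13-[(tert-butyldiphenylsilyl)oxy]-7-formyl-8,12-dimethyl-4-oxotridec-11-en-1-yl]cyclohepta-1,5-diene-1-carboxylate (keto aldehyde) | O=C[C@@H](CCC(=O)CCCC1=CCCC(O[Si](C)(C)C(C)(C)C)=C(C(=O)OC)C1)[C@@H](C)CC/C=C(\C)CO[Si](c2ccccc2)(c2ccccc2)C(C)(C)C | intermediate (not isolated)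
18 | methyl 2-[(tert-butyldimethylsilyl)oxy]-6-{2-[(3S)-3-[(2S,5E)-7-[(tert-butyldiphenylsilyl)oxy]-6-methylhept-5-en-2-yl]-6-oxocyclohex-1-en-1-yl]ethyl}cyclohepta-1,5-diene-1-carboxylate | O=C1CC[C@@H]([C@@H](C)CC/C=C(\C)CO[Si](c2ccccc2)(c2ccccc2)C(C)(C)C)C=C1CCC3=CCCC(O[Si](C)(C)C(C)(C)C)=C(C(=O)OC)C3 | intermediate
19 | tricyclic β-keto ester, C9=C10 tert-butyldimethylsilyl enol ether (C2 ketone, CO2Me on C24, O-22 TBDPS ether) | O=C1CCC=C2CCC3=C(O[Si](C)(C)C(C)(C)C)CC[C@@H]([C@@H](C)CC/C=C(\C)CO[Si](c4ccccc4)(c4ccccc4)C(C)(C)C)[C@@H]3[C@]1(C(=O)OC)C2 | intermediate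
20 | tricyclic β-keto ester, C10 enol triflate | O=C1CCC=C2CCC3=C(OS(=O)(=O)C(F)(F)F)CC[C@@H]([C@@H](C)CC/C=C(\C)CO[Si](c4ccccc4)(c4ccccc4)C(C)(C)C)[C@@H]3[C@]1(C(=O)OC)C2 | intermediate
21 | tricyclic β-keto ester with methyl C11 on C10 | O=C1CCC=C2CCC3=C(C)CC[C@@H]([C@@H](C)CC/C=C(\C)CO[Si](c4ccccc4)(c4ccccc4)C(C)(C)C)[C@@H]3[C@]1(C(=O)OC)C2 | intermediate
22 | (14S,15S,19E,23R,24S) tricyclic C2 ketone, O-22 TBDPS ether | O=C1CCC=C2CCC3=C(C)CC[C@@H]([C@@H](C)CC/C=C(\C)CO[Si](c4ccccc4)(c4ccccc4)C(C)(C)C)[C@@H]3[C@@H]1C2 | intermediate
23 | tert-butyldiphenylsilyl ether of the target | C=C1CCC=C2CCC3=C(C)CC[C@@H]([C@@H](C)CC/C=C(\C)CO[Si](c4ccccc4)(c4ccccc4)C(C)(C)C)[C@@H]3[C@@H]1C2 | intermediate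
24 | CNP0289180.1 | C=C1CCC=C2CCC3=C(C)CC[C@@H]([C@@H](C)CC/C=C(\C)CO)[C@@H]3[C@@H]1C2 | target

## Step count and risks

Total: 18 steps. Longest linear sequence: 12 steps (steps 1–5, then 12–18).

**Step 12 (key step).** The most likely failure is erosion of configuration at C14 through enamine–iminium equilibration of the keto aldehyde during the condensation stage. The second risk is incomplete Michael turnover, because the vinyl ketone cannot be used in large excess.

Fallback, from 6 and 16, returning at 17:

- Pinnick oxidation of 6 gives (3S,6E)-8-[(tert-butyldiphenylsilyl)oxy]-3,7-dimethyloct-6-enoic acid F1.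
- The mixed pivalic anhydride of F1 acylates lithiated (S)-4-benzyloxazolidin-2-one to give the N-acyl oxazolidinone F2.
- The chlorotitanium enolate of F2 (TiCl3(Oi-Pr), i-Pr2NEt) adds to 16 on the face away from the benzyl group, giving the auxiliary-bound Michael adduct F3 with C14 set by the auxiliary.
- LiSEt converts F3 into the ethyl thioester F4.
- Fukuyama reduction (Et3SiH, palladium on carbon) gives keto aldehyde 17, which is condensed to 18 as in the second stage of step 12.

**Step 13.** Three processes may interfere: cation–olefin cyclisation of the side-chain alkene onto the silyl-activated enone, ionisation of the allylic silyl ether, and folding of ring C in the wrong sense, which would invert C24.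

Fallback, from 18, returning at 20:

- KF in MeOH removes only the enol silyl group, giving the free β-keto ester F5 (C24 epimers and enol).
- Cs2CO3 in MeCN effects a reversible intramolecular Michael addition under thermodynamic control, giving the tricyclic diketone F6 (C9 epimers).
- Tf2O with 2,6-di-tert-butyl-4-methylpyridine gives the more substituted enol triflate 20 from the unhindered C10 ketone.

**Step 10.** The most likely failure is cyclopropanation at the monosubstituted double bond of the diene, which would put the chain on the wrong ring carbon.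

Fallback, from 9, returning at 15:

- Rh2(OAc)4-catalysed reaction of 9 with 2-(trimethylsilyloxy)buta-1,3-diene, whose enol ether double bond is by far the more electron-rich, gives methyl 2-[(tert-butyldimethylsilyl)oxy]-6-[(trimethylsilyl)oxy]cyclohepta-1,5-diene-1-carboxylate F7.
- CsF/PhNTf2 converts the simple trimethylsilyl enol ether into the C6 enol triflate F8.
- B-alkyl Suzuki coupling (Pd(dppf)Cl2, K3PO4) with the 9-BBN adduct F9 of N-methoxy-N-methylbut-3-enamide gives 15.

**Step 16.** The enolate must form at a bridgehead, so CO2 loss may be slow. Forcing conditions could then cleave the β-keto ester by retro-Claisen attack or move the bridgehead alkene.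

Fallback, from 21, returning at 22:

- Me3SnOH in 1,2-dichloroethane hydrolyses the methyl ester to the β-keto acid F10.
- The acid is converted (oxalyl chloride, then sodium N-oxypyridine-2-thione) into the Barton ester F11.
- Photolysis with t-BuSH decarboxylates through the C24 radical, which takes hydrogen on the open outer face and needs no planar bridgehead enolate, giving 22.

## Further compounds

F1 | step 12 | (3S,6E)-8-[(tert-butyldiphenylsilyl)oxy]-3,7-dimethyloct-6-enoic acid | OC(=O)C[C@@H](C)CC/C=C(\C)CO[Si](c1ccccc1)(c1ccccc1)C(C)(C)C
F2 | step 12 | (S)-4-benzyl-3-[(3S,6E)-8-[(tert-butyldiphenylsilyl)oxy]-3,7-dimethyloct-6-enoyl]oxazolidin-2-one | O=C(C[C@@H](C)CC/C=C(\C)CO[Si](c1ccccc1)(c1ccccc1)C(C)(C)C)N1[C@@H](Cc2ccccc2)COC1=O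
F3 | step 12 | auxiliary-bound Michael adduct (C14 S, imide in place of the formyl group of 17) | O=C([C@@H](CCC(=O)CCCC1=CCCC(O[Si](C)(C)C(C)(C)C)=C(C(=O)OC)C1)[C@@H](C)CC/C=C(\C)CO[Si](c2ccccc2)(c2ccccc2)C(C)(C)C)N3[C@@H](Cc4ccccc4)COC3=O
F4 | step 12 | S-ethyl thioester corresponding to 17 | CCSC(=O)[C@@H](CCC(=O)CCCC1=CCCC(O[Si](C)(C)C(C)(C)C)=C(C(=O)OC)C1)[C@@H](C)CC/C=C(\C)CO[Si](c2ccccc2)(c2ccccc2)C(C)(C)C
F5 | step 13 | free β-keto ester of 18 (C24 unfixed) | O=C1CC[C@@H]([C@@H](C)CC/C=C(\C)CO[Si](c2ccccc2)(c2ccccc2)C(C)(C)C)C=C1CCC3=CCCC(=O)C(C(=O)OC)C3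
F6 | step 13 | tricyclic C2,C10 diketone with CO2Me on C24 (C9 unfixed) | O=C1CCC=C2CCC3C(=O)CC[C@@H]([C@@H](C)CC/C=C(\C)CO[Si](c4ccccc4)(c4ccccc4)C(C)(C)C)[C@@H]3[C@]1(C(=O)OC)C2
F7 | step 10 | methyl 2-[(tert-butyldimethylsilyl)oxy]-6-[(trimethylsilyl)oxy]cyclohepta-1,5-diene-1-carboxylate | COC(=O)C1=C(O[Si](C)(C)C(C)(C)C)CCC=C(O[Si](C)(C)C)C1
F8 | step 10 | methyl 2-[(tert-butyldimethylsilyl)oxy]-6-[(trifluoromethanesulfonyl)oxy]cyclohepta-1,5-diene-1-carboxylate | COC(=O)C1=C(O[Si](C)(C)C(C)(C)C)CCC=C(OS(=O)(=O)C(F)(F)F)C1
F9 | step 10 | 4-(9-borabicyclo[3.3.1]nonan-9-yl)-N-methoxy-N-methylbutanamide | CON(C)C(=O)CCCB1C2CCCC1CCC2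
F10 | step 16 | β-keto acid of 21 | O=C1CCC=C2CCC3=C(C)CC[C@@H]([C@@H](C)CC/C=C(\C)CO[Si](c4ccccc4)(c4ccccc4)C(C)(C)C)[C@@H]3[C@]1(C(=O)O)C2
F11 | step 16 | Barton ester (2-thioxopyridin-1-yl ester) of F10 | O=C1CCC=C2CCC3=C(C)CC[C@@H]([C@@H](C)CC/C=C(\C)CO[Si](c4ccccc4)(c4ccccc4)C(C)(C)C)[C@@H]3[C@]1(C(=O)On5ccccc5=S)C2
A1 | alternative 1 | iodo ketone (C8 iodide, C10 ketone, ring B open at C8–C9) | C=C1CCC=C(CCI)C[C@H]1[C@@H]2CC(=O)CC[C@H]2[C@@H](C)CC/C=C(\C)CO[Si](C)(C)C(C)(C)C
A2 | alternative 1 | bridged tricyclic C10 ketone | C=C1CCC=C2CC[C@H]3C(=O)CC[C@@H]([C@@H](C)CC/C=C(\C)CO[Si](C)(C)C(C)(C)C)[C@@H]3[C@@H]1C2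
A3 | alternative 2 | ring A allene carrying the 2-cyclopropylallyl arm | C=C=C[C@@H]1C(CCC(=C)C2CC2)=C(C)CC[C@H]1[C@@H](C)CC/C=C(\C)CO[Si](C)(C)C(C)(C)C
A4 | alternative 2 | tert-butyldimethylsilyl ether of the target | C=C1CCC=C2CCC3=C(C)CC[C@@H]([C@@H](C)CC/C=C(\C)CO[Si](C)(C)C(C)(C)C)[C@@H]3[C@@H]1C2
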